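## Structural features

The target 22 is a 2,3-trans-dihydroflavonol: a chroman-4-one in which benzene ring A is fused to the oxygen heterocycle ring C, with a 3-hydroxy-4-methoxyphenyl group (ring B) on C2. Ring A is a fully differentiated phloroglucinol unit: O1 on C8a, a methoxy group on C7, a prenyl chain on C6, a free hydroxyl on C5 hydrogen-bonded to the C4 carbonyl, and hydrogen only on C8. The two stereocenters are neighbours: C2 (R), benzylic and bound to the ring oxygen, and C3 (R), a secondary carbinol next to the ketone, with aryl and hydroxyl trans. The fragile parts are the α-ketol/β-aryloxy ketone array of ring C (base can open it, epimerise it, contract it to a benzofuranone or, with air, dehydrogenate it to the flavonol), the C2–O1 bond (a 4-methoxybenzylic ether that strong acid ionises), and the prenyl group (it cyclises onto the neighbouring 5-OH under acid and rules out hydrogenolysis). The real difficulty is twofold. C2 and C3 must be set in absolute terms without passing through an open-chain intermediate that loses the C2 configuration. Ring A must end with the prenyl group on C6 and not C8, and with the free hydroxyl on C5 and the methyl ether on C7. The key step exploits the fact that O1 and the acyl carbon C4 are attached to the adjacent ring A carbons C8a and C4a, with oxygenated C5 flanking C4a. That is the pattern left when an alkoxy-substituted aryne inserts into the O–C(acyl) bond of a carboxylate, and C2–C3–C4 with their oxygens then map onto a trans-3-arylglycidate whose epoxide carries both stereocenters.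

## Logic of the disconnections

22 to 21: the O–Si bond at the ring B phenol is cut. A protecting group is needed there because the two phenols must be told apart during the work on ring A. A bulky silyl ether is chosen because buffered fluoride removes it without touching the prenyl group, the ketol or the benzylic ether. The forward step must stay close to neutral.

21 to 20: the trisubstituted C=C bond of the prenyl chain is cut, leaving a C6-allyl group. An allyl group can be delivered to carbon by a sigmatropic shift with predictable regiochemistry, whereas a prenyl ether would arrive reversed or at C8. The forward step is a cross-metathesis that must tolerate a free phenol and a free secondary alcohol.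

20 to 19: the C6–CH2 bond is cut and the allyl group is returned to the C5 oxygen. The C6/C8 problem thereby becomes intramolecular: of the two positions ortho to O5, only C6 carries hydrogen. The forward [3,3] shift needs heat, so the medium must be neutral to protect C2 and C3.

19 to 18: the O5–allyl bond is cut. The forward step must allylate the hydrogen-bonded phenol without touching the 3-OH and without base strong enough to open ring C; the ring B phenol is already silylated for that reason.

18 to 17 to 16: the ring B silyl ether is exchanged for an acetal, and the C5 hydroxyl is reconnected to a methyl group. The swap is forced by the key step, which uses fluoride and therefore excludes silyl ethers. Putting a methyl ether on O5 makes ring A a plain 3,5-dimethoxy pattern that comes from a symmetrical phenol. The C4 carbonyl created in the key step later singles out O5 by chelation. The forward step needs a Lewis acid that cleaves only the peri methyl ether and the acetal and leaves the 7- and 4'-methyl ethers and the C2–O1 bond alone.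

16 to 7 and 13: three bonds are cut in one operation, O1–C8a, C4–C4a and O1–C2. This opens ring C and separates ring A (as the aryne precursor 7) from everything else (the glycidate 13), two fragments of similar size. All stereochemistry is placed in 13, where it can be made by catalyst control. The forward step demands a single sense of addition to the aryne, acyl transfer faster than protonation of the aryl anion, and 6-endo rather than 5-exo opening of the epoxide.

13 to 12 to 11: the carboxylate is traced to its ethyl ester and the two epoxide C–O bonds to an (E)-cinnamate. The forward step needs an asymmetric oxygen transfer suited to an electron-poor alkene and of the correct enantiomeric series. The salt must be formed without ever being acidified, since the free acid loses carbon dioxide.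

11 to 9 and 10, and 9 to 8: the alkene is cut into an aldehyde and a phosphonate, and the acetal protecting group is removed. The forward olefination must give the E geometry, which the epoxidation translates into the trans-epoxide.

7 to 5 to 2 to 1: the O–S bond of the triflate and the C–Si bond are cut and the phenol oxygen is returned to a carbamate, which is the ortho-directing group. Because 1 is symmetrical, the two positions between the carbamate and a methoxy group are equivalent and one silylation product results. The forward sequence must avoid acid, which would remove silicon from the electron-rich ring.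

## Other disconnections considered

Alternative 1: The cut is through C3–C4 and O1–C2 of ring C, a retro-hetero-Diels–Alder. In the forward direction a chiral phosphoric acid would dehydrate the benzyl alcohol A2 to an ortho-quinone methide, and this would add to the (E)-styrylboronate A3 to give the trans-chromanyl boronate A1.
- In its favour: both stereocenters would be set in one catalytic event, with the E geometry of A3 carried suprafacially into the trans relationship. The carbon–boron bond can be oxidised with retention to the chroman-3-ol A4. No fluoride is involved, so the ring B silyl ether could be carried from the start. On this last point the alternative is better than the chosen plan, which has to change the ring B protecting group once.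
- Against it: A1 and A4 are at the chroman oxidation level. C4 would have to be oxidised to the ketone late, in competition with the doubly activated benzylic C2–H and on two electron-rich rings. The chelation-controlled unmasking of the 5-OH can only begin after that. The methide from A2 has no substituent on its terminus, so the catalyst would have to control the face of a weakly nucleophilic alkenylboronate rather than the face of the methide.
- Structure: both plans build ring C and leave the ring A substitution for later. The chosen plan delivers ring C at the right oxidation state.
- Mechanism: the alternative creates the stereocenters in the ring-forming step, whereas the chosen plan only transfers them from an epoxide. This is an equal trade between catalyst control and stereospecific transfer.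
- Step economy: the precursors A2 and A3 are shorter to make, but two extra oxidation steps plus the same ring A sequence make the total about equal or slightly longer.

Alternative 2: The cut removes four bonds of ring A (C8–C8a, C5–C6, C7–C8 and C4a–C5). In the forward direction a Wolff rearrangement of the diazoketone A6 would give a vinylketene, which would combine with the methoxyalkyne A7 by (2+2) addition, four-electron ring opening and six-electron closure to the phenol A5.
- In its favour: ring A would arise with the prenyl group on C6, the methoxy group on C7, the hydroxyl on C5 and hydrogen on C8 in one regiodefined event. The end game would shrink to a single desilylation of A5. On ring A regiochemistry and on the number of steps after the key step this alternative is clearly better than the chosen plan.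
- Against it: the burden moves to A6, a 2-aryl-3-silyloxy-dihydropyranone that must already hold both stereocenters and a diazoacetyl group on its enol ether carbon. Its synthesis is long and linear. The C2–O bond of this vinylogous ester and the C3 silyloxy group would have to survive the irradiation or heating needed for the cascade. A7 is a sensitive ynol ether with a skipped alkene that could itself meet the ketene.
- Structure: the alternative builds the aromatic ring last, and the chosen plan builds the heterocycle last.
- Mechanism: the pericyclic cascade is well defined in regiochemistry but would be run on a densely functionalised chiral substrate. The aryne cascade is less proven as a whole but starts from simple, robust partners.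
- Step economy: the alternative has the shorter tail, but probably the longer longest linear sequence because of A6.

Alternative 3: The cut is the C3–C4 bond. In the forward direction a chiral triazolium-derived carbene would convert the ring A aldehyde of the dialdehyde A9 into an acyl-anion equivalent, which would add to the side-chain aldehyde and close ring C as the ketol A8.
- In its favour: the ketol would appear directly at the correct oxidation level. Ring A would be complete, prenyl group included, before the key step. Only acetal removal would remain after A8. On step count after the key step and on freedom from metals and fluoride this alternative is the better one.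
- Against it: the ether carbon of A9 (the future C2) lies α to an aldehyde and carries both an aryl and an aryloxy group, so its configuration cannot be stored. The carbene step would have to set C2 by dynamic resolution and C3 by facial control at once. The carbene would also have to choose the hindered, electron-rich, doubly ortho-substituted aromatic aldehyde over the more electrophilic aliphatic one; the reverse choice would give the isomeric 4-hydroxychroman-3-one. The secondary ketol formed is itself prone to enolisation under the basic conditions. The strong precedent for this ring closure is with ketone acceptors, which give tertiary carbinols.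
- Structure: equal, since both plans close ring C.
- Mechanism: the chosen plan carries pre-formed stereocenters through stereospecific steps, whereas the alternative depends on a double selection that is not secured by the substrate.
- Step economy: comparable overall, because the prenylated salicylaldehyde needed for A9 requires its own regioselective ring A chemistry.

Key step: step 8

Remarks on the design (before the steps):
- Configuration: the (2R,3S)-trans-glycidate gives the (2R,3R) ring. The oxirane carbon that keeps its C–O bond becomes C3 with the same priority order and hence the same descriptor. The benzylic carbon is inverted and changes from S to R.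
- Aryne: the aryne 14 is not itself symmetrical. The symmetry lies in phenol 1, which gives a single silylation product. The single sense of addition to 14 comes from the methoxy group next to the triple bond.
- Assumption: the ketone catalyst of step 6 is the L-configured enantiomer of the acetylated fructose-derived ketone, prepared separately from L-sorbose. The common D-series catalyst would deliver the (2S,3R) glycidate and hence the enantiomer of 22.
- Ring A ethers: both are kept as methyl ethers through the key step. A regioselective route to an unsymmetrical aryne precursor is less secure than chelation-controlled cleavage of the peri ether once the ketone exists.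
- Stoichiometry of step 8: the glycidate salt is used in excess so that the aryne is consumed by carboxylate and not by the product alkoxide.

## Steps

Step 1
Reactants: 1 3,5-dimethoxyphenol
Product: 2 3,5-dimethoxyphenyl N-isopropylcarbamate
Conditions: i-PrNCO, Et3N (cat.), CH2Cl2, rt
Reagents that add atoms: isopropyl isocyanate, CC(C)N=C=O
Why: Amine-catalysed addition of a phenol to an isocyanate (carbamoylation); the N-monoalkyl carbamate is a strong ortho-directing group and can later be removed by mild base through an E1cB pathway.

Step 2
Reactants: 2 3,5-dimethoxyphenyl N-isopropylcarbamate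
Product: 5 3,5-dimethoxy-2-(trimethylsilyl)phenyl N-isopropylcarbamate, via N-silyl carbamate 3 (not isolated), via N,C-bis(silyl) carbamate 4 (not isolated)
Conditions: TMSOTf, TMEDA, Et2O, 0 °C to rt; n-BuLi, TMEDA, −78 °C; TMSCl, −78 °C to rt; aq. NH4Cl
Reagents that add atoms: chlorotrimethylsilane, C[Si](C)(C)Cl
Why: Directed ortho-metalation; the N–H is first masked as the N-silyl carbamate so that the base lithiates the ring at C2, between the carbamate and a methoxy group (C2 and C6 are equivalent, so one product is expected), and the aryllithium is silylated at low temperature before an anionic ortho-Fries shift can occur. Aqueous work-up hydrolyses the N–Si bond.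

Step 3
Reactants: 5 3,5-dimethoxy-2-(trimethylsilyl)phenyl N-isopropylcarbamate
Product: 7 3,5-dimethoxy-2-(trimethylsilyl)phenyl trifluoromethanesulfonate, via 3,5-dimethoxy-2-(trimethylsilyl)phenol 6 (not isolated)
Conditions: DBU, Et2NH, MeCN, 40 °C; then PhNTf2, rt
Reagents that add atoms: N-phenylbis(trifluoromethanesulfonimide), O=S(=O)(N(c1ccccc1)S(=O)(=O)C(F)(F)F)C(F)(F)F
Why: Base-induced E1cB cleavage of the N-monoalkyl carbamate (the isocyanate released is trapped by diethylamine) gives the phenoxide, which is triflated in the same flask by the mild triflyl donor. No acid meets the electron-rich aryl–silicon bond, so protodesilylation is avoided.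

Step 4
Reactants: 8 isovanillin (3-hydroxy-4-methoxybenzaldehyde)
Product: 9 4-methoxy-3-(methoxymethoxy)benzaldehyde
Conditions: MOMCl, i-Pr2NEt, CH2Cl2, 0 °C to rt
Reagents that add atoms: chloromethyl methyl ether, COCCl
Why: O-Alkylation of the phenol to the methoxymethyl acetal; this group withstands the phosphonate anion, the dioxirane, hydroxide and fluoride of the next four steps and is removed later by the boron Lewis acid.

Step 5
Reactants: 9 4-methoxy-3-(methoxymethoxy)benzaldehyde; 10 triethyl phosphonoacetate
Product: 11 ethyl (E)-3-[4-methoxy-3-(methoxymethoxy)phenyl]prop-2-enoate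
Conditions: NaH, THF, 0 °C to rt
Reagents that add atoms: none
Why: Horner–Wadsworth–Emmons olefination of an aromatic aldehyde with a stabilised phosphonate should give the (E)-cinnamate, the geometry that the epoxidation turns into the trans-epoxide.

Step 6
Reactants: 11 ethyl (E)-3-[4-methoxy-3-(methoxymethoxy)phenyl]prop-2-enoate
Product: 12 ethyl (2R,3S)-3-[4-methoxy-3-(methoxymethoxy)phenyl]oxirane-2-carboxylate
Conditions: 4,5-di-O-acetyl-1,2-O-isopropylidene-β-L-erythro-2,3-hexodiulo-2,6-pyranose (0.3 equiv), Oxone (2KHSO5·KHSO4·K2SO4), NaHCO3, Bu4NHSO4, MeCN/aq. Na2EDTA, 0 °C
Reagents that add atoms: potassium peroxymonosulfate (KHSO5, as Oxone), OOS(=O)(=O)[O-].[K+]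
Why: Shi epoxidation with a chiral dioxirane made in the flask; the electron-poor acetylated ketone is the variant suited to β-aryl acrylates, and oxygen is delivered to one face of the alkene through a spiro transition state, so the E geometry becomes the trans-epoxide. The L-configured catalyst is chosen to give the (2R,3S) series, the D-series catalyst being the one that gives (2S,3R) with cinnamates.

Step 7
Reactants: 12 ethyl (2R,3S)-3-[4-methoxy-3-(methoxymethoxy)phenyl]oxirane-2-carboxylate
Product: 13 potassium (2R,3S)-3-[4-methoxy-3-(methoxymethoxy)phenyl]oxirane-2-carboxylate
Conditions: KOH (1.0 equiv), EtOH, 0 °C; salt filtered and dried, never acidified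
Reagents that add atoms: potassium hydroxide, [K+].[OH-]
Why: Ester saponification with one equivalent of hydroxide at low temperature; the salt is collected directly because the free 3-arylglycidic acid would lose carbon dioxide with opening of the epoxide. Neither epoxide carbon is touched.

Step 8
Reactants: 7 3,5-dimethoxy-2-(trimethylsilyl)phenyl trifluoromethanesulfonate; 13 potassium (2R,3S)-3-[4-methoxy-3-(methoxymethoxy)phenyl]oxirane-2-carboxylate (1.5 equiv)
Product: 16 (2R,3R)-3-hydroxy-5,7-dimethoxy-2-[4-methoxy-3-(methoxymethoxy)phenyl]chroman-4-one, via 3,5-dimethoxybenzyne 14 (not isolated), via epoxy ketone phenoxide 15 (not isolated)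
Conditions: CsF, 18-crown-6, THF, 60 °C, slow addition of 7; then AcOH (1 equiv)
Reagents that add atoms: none
Why: Proposed new method: fluoride removes the silyl group of 7 and triflate leaves to give aryne 14, a carboxylate oxygen of 13 adds to it, and the aryl anion so formed attacks its own ester carbonyl through a four-membered adduct that opens to the 2-acylphenoxide 15, whose phenoxide then opens the epoxide; the closest known reaction type is the formal insertion of arynes into the O–C(acyl) bond of carboxylic acids to give ortho-hydroxyaryl ketones, which with acrylic acids continues by oxa-Michael closure to chroman-4-ones, and here an epoxide replaces the enone as the terminating electrophile. The oxygen should add at the aryne carbon meta to the flanking methoxy group (the future C8a), because that places the developing carbanion ortho to the inductively withdrawing oxygen substituent, so the ketone ends on C4a next to the 5-methoxy group. Ring C then closes by 6-endo-tet attack of the phenoxide on the benzylic epoxide carbon in an anti (SN2-type) opening. C2 is the only stereocenter made here and its configuration follows from inversion at the 3S carbon of the epoxide, while C3 is carried over unchanged from C2 of the glycidate, so the trans-epoxide gives the 2,3-trans (2R,3R) product. Three selectivities are needed. The sense of aryne addition is secured by the methoxy group next to the triple bond. Acyl transfer ahead of protonation is secured by the aprotic medium and the preformed salt, which leave no acidic proton. The preference for 6-endo over 5-exo closure (the latter would give a benzofuran-3-one) is secured by the 4-methoxyaryl group, which loosens the benzylic C–O bond and makes that carbon the more electrophilic one. The excess of 13 keeps the aryne from arylating the product alkoxide, and the acetic acid quench neutralises that alkoxide before work-up.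

Step 9
Reactants: 16 (2R,3R)-3-hydroxy-5,7-dimethoxy-2-[4-methoxy-3-(methoxymethoxy)phenyl]chroman-4-one
Product: 17 (2R,3R)-3,5-dihydroxy-2-(3-hydroxy-4-methoxyphenyl)-7-methoxychroman-4-one
Conditions: BCl3 (4 equiv), CH2Cl2, −78 to 0 °C; aq. NaHCO3
Reagents that add atoms: none
Why: Lewis-acid ether cleavage; BCl3 held between the C4 carbonyl and the peri 5-methoxy oxygen removes that methyl group selectively (the 7- and 4'-methyl ethers lack this activation) and cleaves the acetal-type MOM ether in the same operation. The low temperature protects the benzylic C2–O1 bond and the stereocenters.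

Step 10
Reactants: 17 (2R,3R)-3,5-dihydroxy-2-(3-hydroxy-4-methoxyphenyl)-7-methoxychroman-4-one
Product: 18 (2R,3R)-3,5-dihydroxy-7-methoxy-2-[4-methoxy-3-(triisopropylsilyloxy)phenyl]chroman-4-one
Conditions: TIPSCl (1.1 equiv), imidazole, DMF, 0 °C to rt
Reagents that add atoms: chlorotriisopropylsilane, CC(C)[Si](Cl)(C(C)C)C(C)C
Why: Chemoselective silylation; the non-chelated ring B phenol should react with the bulky silyl chloride much faster than the hydrogen-bonded 5-OH or the hindered secondary 3-OH.

Step 11
Reactants: 18 (2R,3R)-3,5-dihydroxy-7-methoxy-2-[4-methoxy-3-(triisopropylsilyloxy)phenyl]chroman-4-one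
Product: 19 (2R,3R)-5-(allyloxy)-3-hydroxy-7-methoxy-2-[4-methoxy-3-(triisopropylsilyloxy)phenyl]chroman-4-one
Conditions: allyl methyl carbonate, Pd(PPh3)4 (5 mol%), THF, 50 °C
Reagents that add atoms: allyl methyl carbonate, C=CCOC(=O)OC
Why: Tsuji–Trost O-allylation; zerovalent palladium ionises the carbonate, the methoxide released deprotonates the most acidic hydroxyl (the 5-phenol) and the phenoxide captures the π-allyl complex. The medium stays essentially neutral, which spares the base-sensitive ketol and the aryl silyl ether and leaves the aliphatic 3-OH alone.

Step 12
Reactants: 19 (2R,3R)-5-(allyloxy)-3-hydroxy-7-methoxy-2-[4-methoxy-3-(triisopropylsilyloxy)phenyl]chroman-4-one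
Product: 20 (2R,3R)-6-allyl-3,5-dihydroxy-7-methoxy-2-[4-methoxy-3-(triisopropylsilyloxy)phenyl]chroman-4-one
Conditions: 1,2-dichlorobenzene, 180 °C, sealed vessel, argon
Reagents that add atoms: none
Why: Aromatic Claisen rearrangement ([3,3]-sigmatropic shift) followed by tautomerisation; C6 is the only position ortho to O5 that carries hydrogen (the other is the ring-fusion carbon C4a), so the allyl group should arrive at C6 and the chelated 5-OH is restored. The neutral solvent avoids base-mediated damage to ring C.

Step 13
Reactants: 20 (2R,3R)-6-allyl-3,5-dihydroxy-7-methoxy-2-[4-methoxy-3-(triisopropylsilyloxy)phenyl]chroman-4-one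
Product: 21 (2R,3R)-3,5-dihydroxy-7-methoxy-6-(3-methylbut-2-en-1-yl)-2-[4-methoxy-3-(triisopropylsilyloxy)phenyl]chroman-4-one
Conditions: second-generation Grubbs catalyst RuCl2(=CHPh)(PCy3)(H2IMes) (5 mol%), 2-methyl-2-butene/CH2Cl2, 40 °C, sealed
Reagents that add atoms: 2-methyl-2-butene, CC=C(C)C
Why: Olefin cross-metathesis of the terminal allyl group with a large excess of the trisubstituted alkene, which caps the chain as the prenyl group and releases propene. Free phenols and alcohols are tolerated by the ruthenium carbene.

Step 14
Reactants: 21 (2R,3R)-3,5-dihydroxy-7-methoxy-6-(3-methylbut-2-en-1-yl)-2-[4-methoxy-3-(triisopropylsilyloxy)phenyl]chroman-4-one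
Product: 22 (2R,3R)-3,5-dihydroxy-2-(3-hydroxy-4-methoxyphenyl)-7-methoxy-6-(3-methylbut-2-en-1-yl)chroman-4-one (CNP0146895.1)
Conditions: Bu4NF, AcOH, THF, 0 °C
Reagents that add atoms: none
Why: Fluoride cleavage of the aryl silyl ether, buffered with acetic acid so that neither the liberated phenoxide nor the ketol is exposed to base. No stereocenter and no acid-sensitive group (prenyl, benzylic ether) is affected.

## Compound list

1 | 3,5-dimethoxyphenol | COc1cc(O)cc(OC)c1 | starting material
2 | 3,5-dimethoxyphenyl N-isopropylcarbamate | COc1cc(OC)cc(OC(=O)NC(C)C)c1 | intermediate
3 | 3,5-dimethoxyphenyl N-isopropyl-N-(trimethylsilyl)carbamate | COc1cc(OC)cc(OC(=O)N(C(C)C)[Si](C)(C)C)c1 | intermediate (not isolated)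
4 | 3,5-dimethoxy-2-(trimethylsilyl)phenyl N-isopropyl-N-(trimethylsilyl)carbamate | COc1cc(OC)c([Si](C)(C)C)c(OC(=O)N(C(C)C)[Si](C)(C)C)c1 | intermediate (not isolated)
5 | 3,5-dimethoxy-2-(trimethylsilyl)phenyl N-isopropylcarbamate | COc1cc(OC)c([Si](C)(C)C)c(OC(=O)NC(C)C)c1 | intermediate
6 | 3,5-dimethoxy-2-(trimethylsilyl)phenol | COc1cc(OC)c([Si](C)(C)C)c(O)c1 | intermediate (not isolated)
7 | 3,5-dimethoxy-2-(trimethylsilyl)phenyl trifluoromethanesulfonate | COc1cc(OC)c([Si](C)(C)C)c(OS(=O)(=O)C(F)(F)F)c1 | intermediate
8 | isovanillin (3-hydroxy-4-methoxybenzaldehyde) | COc1ccc(C=O)cc1O | starting material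
9 | 4-methoxy-3-(methoxymethoxy)benzaldehyde | COCOc1cc(C=O)ccc1OC | intermediate
10 | triethyl phosphonoacetate | CCOC(=O)CP(=O)(OCC)OCC | starting material
11 | ethyl (E)-3-[4-methoxy-3-(methoxymethoxy)phenyl]prop-2-enoate | CCOC(=O)/C=C/c1ccc(OC)c(OCOC)c1 | intermediate
12 | ethyl (2R,3S)-3-[4-methoxy-3-(methoxymethoxy)phenyl]oxirane-2-carboxylate | COc1ccc([C@@H]2O[C@H]2C(=O)OCC)cc1OCOC | intermediate
13 | potassium (2R,3S)-3-[4-methoxy-3-(methoxymethoxy)phenyl]oxirane-2-carboxylate | COc1ccc([C@@H]2O[C@H]2C(=O)[O-])cc1OCOC.[K+] | intermediate
14 | 3,5-dimethoxybenzyne (1,2-didehydro-3,5-dimethoxybenzene) | COC1=CC(OC)=CC#C1 | intermediate (not isolated)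
15 | potassium 3,5-dimethoxy-2-{[(2R,3S)-3-[4-methoxy-3-(methoxymethoxy)phenyl]oxiran-2-yl]carbonyl}phenoxide | COc1ccc([C@@H]2O[C@H]2C(=O)c2c([O-])cc(OC)cc2OC)cc1OCOC.[K+] | intermediate (not isolated)
16 | (2R,3R)-3-hydroxy-5,7-dimethoxy-2-[4-methoxy-3-(methoxymethoxy)phenyl]chroman-4-one | COc1ccc([C@H]2Oc3cc(OC)cc(OC)c3C(=O)[C@@H]2O)cc1OCOC | intermediate
17 | (2R,3R)-3,5-dihydroxy-2-(3-hydroxy-4-methoxyphenyl)-7-methoxychroman-4-one | COc1ccc([C@H]2Oc3cc(OC)cc(O)c3C(=O)[C@@H]2O)cc1O | intermediate
18 | (2R,3R)-3,5-dihydroxy-7-methoxy-2-[4-methoxy-3-(triisopropylsilyloxy)phenyl]chroman-4-one | COc1ccc([C@H]2Oc3cc(OC)cc(O)c3C(=O)[C@@H]2O)cc1O[Si](C(C)C)(C(C)C)C(C)C | intermediate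
19 | (2R,3R)-5-(allyloxy)-3-hydroxy-7-methoxy-2-[4-methoxy-3-(triisopropylsilyloxy)phenyl]chroman-4-one | COc1ccc([C@H]2Oc3cc(OC)cc(OCC=C)c3C(=O)[C@@H]2O)cc1O[Si](C(C)C)(C(C)C)C(C)C | intermediate
20 | (2R,3R)-6-allyl-3,5-dihydroxy-7-methoxy-2-[4-methoxy-3-(triisopropylsilyloxy)phenyl]chroman-4-one | COc1ccc([C@H]2Oc3cc(OC)c(CC=C)c(O)c3C(=O)[C@@H]2O)cc1O[Si](C(C)C)(C(C)C)C(C)C | intermediate
21 | (2R,3R)-3,5-dihydroxy-7-methoxy-6-(3-methylbut-2-en-1-yl)-2-[4-methoxy-3-(triisopropylsilyloxy)phenyl]chroman-4-one | COc1ccc([C@H]2Oc3cc(OC)c(CC=C(C)C)c(O)c3C(=O)[C@@H]2O)cc1O[Si](C(C)C)(C(C)C)C(C)C | intermediate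
22 | (2R,3R)-3,5-dihydroxy-2-(3-hydroxy-4-methoxyphenyl)-7-methoxy-6-(3-methylbut-2-en-1-yl)chroman-4-one | COc1ccc([C@H]2Oc3cc(OC)c(CC=C(C)C)c(O)c3C(=O)[C@@H]2O)cc1O | target

## Step count and least certain steps

Total step count: 14 (steps 1–3 make the aryne precursor, steps 4–7 the glycidate, step 8 joins them, steps 9–14 finish ring A and remove the last protecting group).
Longest linear sequence: 11 steps (steps 4 to 14, from 8).

Step 8 (key step, proposed new method). Four things could go wrong.
- The phenoxide 15 could close in the 5-exo sense onto the carbon next to the ketone, because the second ortho substituent twists the aryl ketone and a bare phenoxide favours the more SN2-like site.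
- The aryne could be consumed by the product alkoxide or by 15 instead of the weakly nucleophilic carboxylate.
- The glycidate salt could decompose thermally before it is arylated.
- The aryl anion could be protonated before acyl transfer if adventitious water is present.

Isolating the phenol of 15 and closing it with a mild Lewis acid would be a change of conditions only. The fallback proper uses known chalcone-epoxide chemistry. It sets out from 9 and comes back to the route at 17. Commercial 1-(2,6-dihydroxy-4-methoxyphenyl)ethanone F1 would be protected on both phenols (MOMCl, NaH, DMF) to give 1-[4-methoxy-2,6-bis(methoxymethoxy)phenyl]ethanone F2. Claisen–Schmidt condensation of F2 with 9 (KOH, EtOH) should give the chalcone (E)-1-[4-methoxy-2,6-bis(methoxymethoxy)phenyl]-3-[4-methoxy-3-(methoxymethoxy)phenyl]prop-2-en-1-one F3. Julia–Colonna epoxidation (poly-L-leucine, urea–H2O2, DBU, THF) should give [(2R,3S)-3-[4-methoxy-3-(methoxymethoxy)phenyl]oxiran-2-yl][4-methoxy-2,6-bis(methoxymethoxy)phenyl]methanone F4. Hydrogen chloride in methanol at 45 °C would then remove all three acetals and let one of the two equivalent phenols open the epoxide at the benzylic carbon, giving 17 directly. In this branch the free 5-OH comes from the symmetrical ketone, so step 9 is not needed.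

Step 6. The likely failures are slow oxygen transfer to the electron-poor alkene with loss of the catalyst by Baeyer–Villiger oxidation, incomplete facial selectivity, and acid-promoted opening of the electron-rich benzylic epoxide during isolation. The L-series catalyst also has to be prepared. The fallback replaces catalyst control by resolution. It sets out from 9 and comes back at 13. Darzens condensation of 9 with methyl chloroacetate (NaOMe, MeOH, −10 °C) should give racemic methyl trans-3-[4-methoxy-3-(methoxymethoxy)phenyl]oxirane-2-carboxylate F5. Enantioselective hydrolysis with the lipase from Serratia marcescens (toluene/aqueous buffer, pH 8) is expected to consume the (2S,3R) ester, whose acid decarboxylates and is washed out as the aldehyde bisulfite adduct. This leaves methyl (2R,3S)-3-[4-methoxy-3-(methoxymethoxy)phenyl]oxirane-2-carboxylate F6, which KOH in methanol at 0 °C converts into 13.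

Step 9. The likely failures are over-reaction of the excess Lewis acid (loss of the 4'-methyl group assisted by the neighbouring boron aryloxide once the acetal has gone), ionisation of the C2–O1 bond with epimerisation at C2, and alkylation of the electron-rich rings by the chloromethyl ether released. The fallback separates the two deprotections. It sets out from 16 and comes back at 18. Catalytic HCl in methanol at room temperature should remove only the acetal and give (2R,3R)-3-hydroxy-2-(3-hydroxy-4-methoxyphenyl)-5,7-dimethoxychroman-4-one F7. Silylation (TIPSCl, imidazole, DMF) gives (2R,3R)-3-hydroxy-5,7-dimethoxy-2-[4-methoxy-3-(triisopropylsilyloxy)phenyl]chroman-4-one F8. About two equivalents of BCl3 at −78 °C then perform only the chelation-controlled cleavage of the 5-methyl ether to give 18.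

Step 12. The likely failures are thermal damage to ring C (dehydrogenation to the flavonol, epimerisation, migration of the silyl group) at the temperature the rearrangement needs, and partial onward shift of the allyl group to C8. The fallback replaces the O-to-C shift by halogenation and cross-coupling. It sets out from 18 and comes back at 21, so steps 11 to 13 are bypassed. Iodination ortho to the free 5-OH with benzyltrimethylammonium dichloroiodate and CaCO3 in CH2Cl2/MeOH should give (2R,3R)-3,5-dihydroxy-6-iodo-7-methoxy-2-[4-methoxy-3-(triisopropylsilyloxy)phenyl]chroman-4-one F9. Stille coupling of F9 with tributyl(3-methylbut-2-en-1-yl)stannane (Pd(PPh3)4, DMF, 90 °C) should give 21.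

## Further compounds

F1 | step 8 | 1-(2,6-dihydroxy-4-methoxyphenyl)ethanone (commercial) | CC(=O)c1c(O)cc(OC)cc1O
F2 | step 8 | 1-[4-methoxy-2,6-bis(methoxymethoxy)phenyl]ethanone | CC(=O)c1c(OCOC)cc(OC)cc1OCOC
F3 | step 8 | (E)-1-[4-methoxy-2,6-bis(methoxymethoxy)phenyl]-3-[4-methoxy-3-(methoxymethoxy)phenyl]prop-2-en-1-one | COCOc1cc(OC)cc(OCOC)c1C(=O)/C=C/c1ccc(OC)c(OCOC)c1
F4 | step 8 | [(2R,3S)-3-[4-methoxy-3-(methoxymethoxy)phenyl]oxiran-2-yl][4-methoxy-2,6-bis(methoxymethoxy)phenyl]methanone | COc1ccc([C@@H]2O[C@H]2C(=O)c2c(OCOC)cc(OC)cc2OCOC)cc1OCOC
F5 | step 6 | methyl trans-3-[4-methoxy-3-(methoxymethoxy)phenyl]oxirane-2-carboxylate (racemate, one enantiomer drawn) | COc1ccc([C@@H]2O[C@H]2C(=O)OC)cc1OCOC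
F6 | step 6 | methyl (2R,3S)-3-[4-methoxy-3-(methoxymethoxy)phenyl]oxirane-2-carboxylate (single enantiomer) | COc1ccc([C@@H]2O[C@H]2C(=O)OC)cc1OCOC
F7 | step 9 | (2R,3R)-3-hydroxy-2-(3-hydroxy-4-methoxyphenyl)-5,7-dimethoxychroman-4-one | COc1ccc([C@H]2Oc3cc(OC)cc(OC)c3C(=O)[C@@H]2O)cc1O
F8 | step 9 | (2R,3R)-3-hydroxy-5,7-dimethoxy-2-[4-methoxy-3-(triisopropylsilyloxy)phenyl]chroman-4-one | COc1ccc([C@H]2Oc3cc(OC)cc(OC)c3C(=O)[C@@H]2O)cc1O[Si](C(C)C)(C(C)C)C(C)C
F9 | step 12 | (2R,3R)-3,5-dihydroxy-6-iodo-7-methoxy-2-[4-methoxy-3-(triisopropylsilyloxy)phenyl]chroman-4-one | COc1ccc([C@H]2Oc3cc(OC)c(I)c(O)c3C(=O)[C@@H]2O)cc1O[Si](C(C)C)(C(C)C)C(C)C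
A1 | alternative 1 | trans-5,7-dimethoxy-2-[4-methoxy-3-(triisopropylsilyloxy)phenyl]chroman-3-yl pinacol boronate (same spatial arrangement at C2 and C3 as 22) | COc1ccc([C@H]2Oc3cc(OC)cc(OC)c3C[C@@H]2B4OC(C)(C)C(C)(C)O4)cc1O[Si](C(C)C)(C(C)C)C(C)C
A2 | alternative 1 | 2-(hydroxymethyl)-3,5-dimethoxyphenol | COc1cc(O)c(CO)c(OC)c1
A3 | alternative 1 | 2-[(E)-2-[4-methoxy-3-(triisopropylsilyloxy)phenyl]ethenyl]-4,4,5,5-tetramethyl-1,3,2-dioxaborolane | COc1ccc(/C=C/B2OC(C)(C)C(C)(C)O2)cc1O[Si](C(C)C)(C(C)C)C(C)C
A4 | alternative 1 | (2R,3S)-5,7-dimethoxy-2-[4-methoxy-3-(triisopropylsilyloxy)phenyl]chroman-3-ol | COc1ccc([C@H]2Oc3cc(OC)cc(OC)c3C[C@@H]2O)cc1O[Si](C(C)C)(C(C)C)C(C)C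
A5 | alternative 2 | 3,3'-bis-O-(tert-butyldimethylsilyl) ether of 22 | COc1ccc([C@H]2Oc3cc(OC)c(CC=C(C)C)c(O)c3C(=O)[C@@H]2O[Si](C)(C)C(C)(C)C)cc1O[Si](C)(C)C(C)(C)C
A6 | alternative 2 | (2R,3R)-3-(tert-butyldimethylsilyloxy)-2-[3-(tert-butyldimethylsilyloxy)-4-methoxyphenyl]-6-(2-diazoacetyl)-2,3-dihydro-4H-pyran-4-one | COc1ccc([C@H]2OC(C(=O)C=[N+]=[N-])=CC(=O)[C@@H]2O[Si](C)(C)C(C)(C)C)cc1O[Si](C)(C)C(C)(C)C
A7 | alternative 2 | 1-methoxy-5-methylhex-4-en-1-yne | COC#CCC=C(C)C
A8 | alternative 3 | (2R,3R)-3-hydroxy-7-methoxy-5-(methoxymethoxy)-2-[4-methoxy-3-(methoxymethoxy)phenyl]-6-(3-methylbut-2-en-1-yl)chroman-4-one | COc1ccc([C@H]2Oc3cc(OC)c(CC=C(C)C)c(OCOC)c3C(=O)[C@@H]2O)cc1OCOC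
A9 | alternative 3 | 2-[2-formyl-5-methoxy-3-(methoxymethoxy)-4-(3-methylbut-2-en-1-yl)phenoxy]-2-[4-methoxy-3-(methoxymethoxy)phenyl]acetaldehyde (ether carbon configurationally labile, drawn without configuration) | COc1ccc(C(C=O)Oc2cc(OC)c(CC=C(C)C)c(OCOC)c2C=O)cc1OCOC
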